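**Plan**

1. The six carbons of the cyclohexene are called C-a (alkene carbon on quinolone A), C-b (alkene CH), C-c (quaternary carbon with O and Me), C-d (CH2), C-e (CH on quinolone B) and C-f (CH beside CMe2). The retrosynthesis cuts C-e–C-f and C-b–C-c, a [3+3] disconnection, into a 2-methylpyrano[3,2-c]quinolinium ion (ring B half) and a 4-(silylmethyl)pyranoquinolone (ring A half).
2. This works because C-c and C-e are C2 and C4 of pyran ring B, the two electrophilic carbons of a benzopyrylium ion. C-f, C-a and C-b are C3, C4 and the exocyclic carbon on C4 of pyran ring A, an allylsilane that can act twice as a carbon nucleophile.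
3. Both halves go back to one quinolone, 4-hydroxy-7,8-dimethoxy-1-methylquinolin-2-one, made from 2,3-dimethoxyaniline and a malonate.
4. Forward: quinolone; ring A by acylation/oxa-Michael addition, enol triflate, allylsilane; ring B as a pyrylium salt stored as its methyl ketal; the union of the halves closes the carbocycle last.
5. Stereochemistry: C-e is set by the chiral counter-anion of the pyrylium ion (catalysis). C-f is set in the same bond formation under substrate control (CMe2 exo). C-c follows from the geometry of the bridge.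

Key step: step 7

Assumption: the (R)-phosphoramide is taken to expose the face of C-e that leads to 17; the sense of induction has to be found by experiment, and the (S)-catalyst is used if it is the reverse.

**Step 1**
Reactants: 1 2,3-dimethoxyaniline
Product: 3 2,3-dimethoxy-N-methylaniline, via N-(methoxymethyl)aniline 2 (not isolated)
Conditions: (CH2O)n, NaOMe, MeOH, 65 °C; then NaBH4, 65 °C
Reagents that add atoms: formaldehyde (as paraformaldehyde) C=O
Why: Mono-N-methylation through the hemiaminal ether and hydride reduction should stop at the secondary amine, because only the primary amine forms the N-(methoxymethyl) intermediate.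

**Step 2**
Reactants: 3 2,3-dimethoxy-N-methylaniline; 4 bis(2,4,6-trichlorophenyl) malonate
Product: 6 4-hydroxy-7,8-dimethoxy-1-methylquinolin-2(1H)-one, via aryl malonamate 5 (not isolated)
Conditions: neat, 220 °C, 2,4,6-trichlorophenol distilled off
Reagents that add atoms: none
Why: Thermal N-acylation by the active malonate and intramolecular C-acylation at the only free ortho position (para to a methoxy group) should give the 4-hydroxyquinolone (active-malonate quinolone synthesis).

**Step 3**
Reactants: 6 4-hydroxy-7,8-dimethoxy-1-methylquinolin-2(1H)-one; 7 3-methylbut-2-enoic acid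
Product: 9 7,8-dimethoxy-2,2,6-trimethyl-2,3-dihydro-4H-pyrano[3,2-c]quinoline-4,5(6H)-dione, via 3-senecioylquinolone 8 (not isolated)
Conditions: P2O5/MeSO3H (1:10), 70 °C
Reagents that add atoms: none
Why: Friedel–Crafts acylation at C3 of the vinylogous acid followed by oxa-Michael addition of the 4-OH to the β,β-dimethyl enone should close pyran ring A as the chromanone.

**Step 4**
Reactants: 9 7,8-dimethoxy-2,2,6-trimethyl-2,3-dihydro-4H-pyrano[3,2-c]quinoline-4,5(6H)-dione
Product: 10 7,8-dimethoxy-2,2,6-trimethyl-5-oxo-5,6-dihydro-2H-pyrano[3,2-c]quinolin-4-yl trifluoromethanesulfonate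
Conditions: KN(SiMe3)2 added to 9 and PhNTf2, THF, −78 °C
Reagents that add atoms: N-phenylbis(trifluoromethanesulfonimide) O=S(=O)(N(c1ccccc1)S(=O)(=O)C(F)(F)F)C(F)(F)F
Why: Enolate O-sulfonylation at the only α-CH2 should give the enol triflate, with the electrophile present from the start so that the enolate is trapped as it forms.

**Step 5**
Reactants: 10 7,8-dimethoxy-2,2,6-trimethyl-5-oxo-5,6-dihydro-2H-pyrano[3,2-c]quinolin-4-yl trifluoromethanesulfonate
Product: 11 7,8-dimethoxy-2,2,6-trimethyl-4-[(trimethylsilyl)methyl]-2,6-dihydro-5H-pyrano[3,2-c]quinolin-5-one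
Conditions: Me3SiCH2MgCl, Pd(PPh3)4 (5 mol %), THF, 0 to 25 °C
Reagents that add atoms: (trimethylsilyl)methylmagnesium chloride C[Si](C)(C)C[Mg]Cl
Why: Kumada–Corriu coupling of an enol triflate with the α-silyl Grignard reagent, which has no β-hydrogen, is the standard route to allylsilanes, and the low temperature should spare the lactam.

**Step 6**
Reactants: 6 4-hydroxy-7,8-dimethoxy-1-methylquinolin-2(1H)-one; 12 4,4-dimethoxybutan-2-one
Product: 14 2,7,8-trimethoxy-2,6-dimethyl-2,6-dihydro-5H-pyrano[3,2-c]quinolin-5-one (racemic ketal), via pyranoquinolinium tetrafluoroborate 13 (not isolated)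
Conditions: HBF4·OEt2, AcOH, 25 °C; then MeOH, NaHCO3, 0 °C
Reagents that add atoms: methanol CO
Why: C3 attacks the oxocarbenium ion of the acetal, and elimination plus cyclodehydration onto the ketone should give the aromatic 2-methylpyrylium ion (benzopyrylium synthesis from a phenol-type enol and a β-keto acetal), which methanol traps at C2 as the ketal.

**Step 7**
Reactants: 11 7,8-dimethoxy-2,2,6-trimethyl-4-[(trimethylsilyl)methyl]-2,6-dihydro-5H-pyrano[3,2-c]quinolin-5-one; 14 2,7,8-trimethoxy-2,6-dimethyl-2,6-dihydro-5H-pyrano[3,2-c]quinolin-5-one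
Product: 17 CNP0237003 (S at C-c; R at C-e; S at C-f), via pyranoquinolinium ion pair 15 (not isolated), via methylidene 4H-pyran adduct 16 (not isolated)
Conditions: (R)-3,3′-bis(2,4,6-triisopropylphenyl)-1,1′-binaphthyl-2,2′-diyl N-triflylphosphoramide (10 mol %), PhMe, −60 to 0 °C, 14 added slowly
Reagents that add atoms: none
Why: Proposed new method: the acid should ionise ketal 14 to the aromatic pyranoquinolinium ion 15, whose C4 (C-e) is attacked by the γ-carbon (C-f) of allylsilane 11 in an SE2′ Hosomi–Sakurai step that expels silicon as Me3SiOMe and leaves the exocyclic methylene of 16; the regenerated acid then protonates the 4H-pyran enol ether of 16 at C-d, the methylene carbon (C-b) attacks the 2-methyl oxocarbenium carbon (C-c), and the tertiary cation at C-a loses a proton from C-b. The closest known reactions are the [3+3] annulations of flavylium ions with O,C-dinucleophiles to 2,8-dioxabicyclo[3.3.1]nonanes, chiral counter-anion control of additions to benzopyrylium and oxocarbenium ions, and the acid-induced chromene-to-citran cyclisation; an all-carbon allyl 1,3-dinucleophile has not been used in this way. The carbocycle is the only ring closed: C-e–C-f forms between the two halves, and the ring then closes by a cation–olefin (Prins-type) attack in which the alkene lies inside the new six-membered ring and the C=O+ bond outside it. C-e is set by the chiral phosphoramidate anion, which should shield one face of C4 of 15; C-f is set in the same bond formation, and only the adduct that keeps the CMe2 carbon on the exo face, away from the C2 carbonyl of quinolone B, should be able to close; C-c is fixed by geometry, because the arm on C-e reaches the oxocarbenium carbon only from its own face of ring B. The step needs attack at C4 and not C2 of 15 (C2 carries the methyl group), C-f and not C-b as the first nucleophilic carbon (enforced by the silyl group, which leaves only in an SE2′ event), and final proton loss from C-b and not C-f (loss from C-f would force the CMe2 carbon into the plane beside the lactam carbonyl of quinolone B).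

**Compound list**

1 | 2,3-dimethoxyaniline | COc1cccc(N)c1OC | starting material
2 | N-(methoxymethyl)-2,3-dimethoxyaniline (not isolated) | COCNc1cccc(OC)c1OC | intermediate
3 | 2,3-dimethoxy-N-methylaniline | CNc1cccc(OC)c1OC | intermediate
4 | bis(2,4,6-trichlorophenyl) malonate | O=C(CC(=O)Oc1c(Cl)cc(Cl)cc1Cl)Oc1c(Cl)cc(Cl)cc1Cl | starting material
5 | 2,4,6-trichlorophenyl 3-[(2,3-dimethoxyphenyl)(methyl)amino]-3-oxopropanoate (not isolated) | COc1cccc(N(C)C(=O)CC(=O)Oc2c(Cl)cc(Cl)cc2Cl)c1OC | intermediate
6 | 4-hydroxy-7,8-dimethoxy-1-methylquinolin-2(1H)-one | COc1ccc2c(O)cc(=O)n(C)c2c1OC | intermediate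
7 | 3-methylbut-2-enoic acid | CC(C)=CC(=O)O | starting material
8 | 4-hydroxy-7,8-dimethoxy-1-methyl-3-(3-methylbut-2-enoyl)quinolin-2(1H)-one (not isolated) | COc1ccc2c(O)c(C(=O)C=C(C)C)c(=O)n(C)c2c1OC | intermediate
9 | 7,8-dimethoxy-2,2,6-trimethyl-2,3-dihydro-4H-pyrano[3,2-c]quinoline-4,5(6H)-dione | COc1ccc2c3c(c(=O)n(C)c2c1OC)C(=O)CC(C)(C)O3 | intermediate
10 | 7,8-dimethoxy-2,2,6-trimethyl-5-oxo-5,6-dihydro-2H-pyrano[3,2-c]quinolin-4-yl trifluoromethanesulfonate | COc1ccc2c3c(c(=O)n(C)c2c1OC)C(OS(=O)(=O)C(F)(F)F)=CC(C)(C)O3 | intermediate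
11 | 7,8-dimethoxy-2,2,6-trimethyl-4-[(trimethylsilyl)methyl]-2,6-dihydro-5H-pyrano[3,2-c]quinolin-5-one | COc1ccc2c3c(c(=O)n(C)c2c1OC)C(C[Si](C)(C)C)=CC(C)(C)O3 | intermediate
12 | 4,4-dimethoxybutan-2-one | CC(=O)CC(OC)OC | starting material
13 | 7,8-dimethoxy-2,6-dimethyl-5-oxo-5,6-dihydropyrano[3,2-c]quinolin-1-ium tetrafluoroborate (not isolated) | Cc1ccc2c(=O)n(C)c3c(OC)c(OC)ccc3c2[o+]1.F[B-](F)(F)F | intermediate
14 | 2,7,8-trimethoxy-2,6-dimethyl-2,6-dihydro-5H-pyrano[3,2-c]quinolin-5-one (racemic at the ketal carbon) | COC1(C)C=Cc2c(c3ccc(OC)c(OC)c3n(C)c2=O)O1 | intermediate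
15 | 7,8-dimethoxy-2,6-dimethyl-5-oxo-5,6-dihydropyrano[3,2-c]quinolin-1-ium paired with the phosphoramidate anion of the catalyst (cation shown; not isolated) | Cc1ccc2c(=O)n(C)c3c(OC)c(OC)ccc3c2[o+]1 | intermediate
16 | (3S)-7,8-dimethoxy-3-[(4R)-7,8-dimethoxy-2,6-dimethyl-5-oxo-5,6-dihydro-4H-pyrano[3,2-c]quinolin-4-yl]-2,2,6-trimethyl-4-methylidene-3,4-dihydro-2H-pyrano[3,2-c]quinolin-5(6H)-one (not isolated) | COc1ccc2c3c(c(=O)n(C)c2c1OC)C(=C)[C@H]([C@H]4C=C(C)Oc5c4c(=O)n(C)c4c(OC)c(OC)ccc54)C(C)(C)O3 | intermediate
17 | CNP0237003 (S at C-c; R at C-e; S at C-f) | COc1ccc2c3c(c(=O)n(C)c2c1OC)C1=C[C@]2(C)C[C@@H](c4c(c5ccc(OC)c(OC)c5n(C)c4=O)O2)[C@@H]1C(C)(C)O3 | target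

**Step count**

Total steps: 7. Longest linear sequence: 6 (steps 1, 2, 3, 4, 5, 7).

**Steps most likely to fail**

Step 7. Several processes may go wrong:
- Facial and relative control in the first C–C bond formation may be insufficient, and the adduct with the wrong relative configuration is not expected to close.
- The last proton may be lost from the ring-fusion carbon instead of the methylene, which moves the alkene into ring A.
- The allylsilane may be protodesilylated before coupling, which hands the nucleophilicity to the exocyclic carbon.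
- The 2-methylpyrylium ion may condense with itself through its methylene base.

The fallback separates the events and uses known reaction types; it sets out from 9 and 14 and comes back at 16. Soft enolisation of 9 (Me3SiOTf, Et3N, CH2Cl2, 0 °C) gives the trimethylsilyl enol ether F1. F1 adds to C4 of the pyranoquinolinium ion generated from 14 under the same chiral N-triflylphosphoramide, a Mukaiyama-type addition of a silyl enol ether to a benzopyrylium ion under chiral acid control. This gives the ketone F2, whose C-f centre is α to the ketone and can be equilibrated. Me3SiCH2MgCl/CeCl3 (THF, −78 °C) adds to the ketone to give the β-hydroxysilane F3. Camphorsulfonic acid (CH2Cl2, 0 °C) effects Peterson elimination to 16, which the same acid should close to 17 by the Prins-type step.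

Step 6. The pyrylium salt may be deprotonated at its methyl group during the methanol quench and oligomerise, or a second quinolone may add to C4 of the cation. The fallback sets out from 6 and comes back at 14. Conjugate addition of 6 to but-3-yn-2-one (DABCO cat., MeCN, 25 °C) gives the (Z)-enone, which should close to the cyclic hemiketal F4, a ring–chain tautomer of the warfarin type. Pyridinium p-toluenesulfonate, HC(OMe)3 and MeOH at 25 °C then exchange OH for OMe to give 14 without a pyrylium salt being handled in base.

Step 4. The potassium enolate may open ring A by β-elimination of the quinolone oxygen (retro-oxa-Michael) faster than it is sulfonylated. The fallback sets out from 9 and comes back at 16. MeMgBr/CeCl3 (THF, −78 °C) adds to the ketone to give the tertiary alcohol F5, and TsOH (PhH, 80 °C) dehydrates it to the 4-methylchromene F6. F6 takes the place of 11 in step 7: after attack of C-f on 15 the cation loses a proton from the methyl group instead of a silyl group, which gives 16. Silicon no longer fixes which carbon attacks first.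

**Further compounds**

F1 | step 7 | 7,8-dimethoxy-2,2,6-trimethyl-4-[(trimethylsilyl)oxy]-2,6-dihydro-5H-pyrano[3,2-c]quinolin-5-one | COc1ccc2c3c(c(=O)n(C)c2c1OC)C(O[Si](C)(C)C)=CC(C)(C)O3
F2 | step 7 | (3R)-7,8-dimethoxy-3-[(4R)-7,8-dimethoxy-2,6-dimethyl-5-oxo-5,6-dihydro-4H-pyrano[3,2-c]quinolin-4-yl]-2,2,6-trimethyl-2,3-dihydro-4H-pyrano[3,2-c]quinoline-4,5(6H)-dione (same spatial arrangement as 16) | COc1ccc2c3c(c(=O)n(C)c2c1OC)C(=O)[C@H]([C@H]4C=C(C)Oc5c4c(=O)n(C)c4c(OC)c(OC)ccc54)C(C)(C)O3
F3 | step 7 | β-hydroxysilane from F2: 4-hydroxy-4-[(trimethylsilyl)methyl] compound, carbinol carbon of either configuration, the two methine carbons as in 16 | COc1ccc2c3c(c(=O)n(C)c2c1OC)C(O)(C[Si](C)(C)C)[C@H]([C@H]4C=C(C)Oc5c4c(=O)n(C)c4c(OC)c(OC)ccc54)C(C)(C)O3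
F4 | step 6 | 2-hydroxy-7,8-dimethoxy-2,6-dimethyl-2,6-dihydro-5H-pyrano[3,2-c]quinolin-5-one (racemic hemiketal) | CC1(O)C=Cc2c(c3ccc(OC)c(OC)c3n(C)c2=O)O1
F5 | step 4 | 4-hydroxy-7,8-dimethoxy-2,2,4,6-tetramethyl-3,4-dihydro-2H-pyrano[3,2-c]quinolin-5(6H)-one (racemic) | COc1ccc2c3c(c(=O)n(C)c2c1OC)C(C)(O)CC(C)(C)O3
F6 | step 4 | 7,8-dimethoxy-2,2,4,6-tetramethyl-2,6-dihydro-5H-pyrano[3,2-c]quinolin-5-one | COc1ccc2c3c(c(=O)n(C)c2c1OC)C(C)=CC(C)(C)O3
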